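## Retrosynthetic overview

1. Target ⇒ 1-[3,4-bis(benzyloxy)benzyl]-6-(3,4-dimethoxyphenyl)-3-oxabicyclo[3.1.0]hexan-2-one: one hydrogenolysis cuts the donor–acceptor cyclopropane bond (C1–C6) and both O-benzyl groups; the trans lactone is the thermodynamic one.
2. Bicyclic lactone ⇒ (E)-3-(3,4-dimethoxyphenyl)allyl 2-diazo-3-arylpropanoate: an enantioselective intramolecular carbene cyclopropanation closes the γ-lactone and the cyclopropane in the same event, with every carbon of the target already in place.
3. Diazo ester ⇒ cinnamyl-type acetoacetate + 3,4-bis(benzyloxy)benzyl chloride (C-alkylation, deacylative diazo transfer) ⇒ 3,4-dimethoxycinnamyl alcohol + diketene–acetone adduct.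
4. Order of rings: both arenes are bought; lactone and cyclopropane form together; the cyclopropane is opened last and the lactone stays.

Assumption: (E)-3,4-dimethoxycinnamyl alcohol and 3,4-bis(benzyloxy)benzyl chloride are bought as catalogue items; the facial sense of the step 3 cyclopropanation is not known in advance, so the first run settles which mirror-image form of Rh2(PTTL)4 (dirhodium tetrakis[N-phthaloyl-tert-leucinate]) gives 8.

## Route

Step 1
Reactants: 1 (E)-3-(3,4-dimethoxyphenyl)prop-2-en-1-ol; 2 2,2,6-trimethyl-4H-1,3-dioxin-4-one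
Product: 4 (E)-3-(3,4-dimethoxyphenyl)allyl 3-oxobutanoate, via acetylketene 3 (not isolated)
Conditions: xylene, 125 °C, 1 h, acetone distilled out
Reagents that add atoms: none
Why: Thermal retro-hetero-Diels–Alder of the dioxinone releases acetone and acetylketene, which the primary allylic alcohol traps (acetoacetylation); no stereocentre is formed and the E-alkene is untouched.

Step 2
Reactants: 4 (E)-3-(3,4-dimethoxyphenyl)allyl 3-oxobutanoate; 5 1,2-bis(benzyloxy)-4-(chloromethyl)benzene
Product: 7 (E)-3-(3,4-dimethoxyphenyl)allyl 3-[3,4-bis(benzyloxy)phenyl]-2-diazopropanoate, via benzylated keto ester 6 (not isolated)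
Conditions: K2CO3, NaI (cat.), MeCN, 50 °C; then p-ABSA, DBU, 0 °C to rt
Reagents that add atoms: 4-acetamidobenzenesulfonyl azide (p-ABSA), CC(=O)Nc1ccc(cc1)S(=O)(=O)N=[N+]=[N-]
Why: Iodide-assisted SN2 C-benzylation of the acetoacetate is followed by Regitz deacylative diazo transfer, in which the sulfonyl azide adds to the enolate of 6 and the acetyl group leaves on the sulfonamide nitrogen; the racemic α-centre of 6 becomes the sp2 diazo carbon.

Step 3
Reactants: 7 (E)-3-(3,4-dimethoxyphenyl)allyl 3-[3,4-bis(benzyloxy)phenyl]-2-diazopropanoate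
Product: 8 (1S,5R,6S)-1-[3,4-bis(benzyloxy)benzyl]-6-(3,4-dimethoxyphenyl)-3-oxabicyclo[3.1.0]hexan-2-one
Conditions: Rh2(PTTL)4 (1 mol %, used as whichever enantiomer delivers 8), toluene–CH2Cl2, −78 °C to −40 °C, slow addition of 7
Reagents that add atoms: none
Why: Proposed new method: the chiral dirhodium tetracarboxylate turns 7 into an electrophilic rhodium carbene that adds in a concerted, stereospecific way to the tethered E-alkene, closing cyclopropane and γ-lactone together (the cis fusion fixes C1 relative to C5, the E-alkene puts the aryl exo at C6, and the catalyst's choice of alkene face sets C5 = R), while the bulky tert-leucinate ligands and −78 °C hold back the competing 1,2-hydride shift of the β-CH2 to the cinnamate; the closest known reaction types are the enantioselective intramolecular cyclopropanation of allylic diazoacetates and α-diazopropionates with chiral dirhodium catalysts and the low-temperature intermolecular cyclopropanation of α-alkyl-α-diazoesters with this same catalyst.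

Step 4
Reactants: 8 (1S,5R,6S)-1-[3,4-bis(benzyloxy)benzyl]-6-(3,4-dimethoxyphenyl)-3-oxabicyclo[3.1.0]hexan-2-one
Product: 10 (3R,4R)-3-(3,4-dihydroxybenzyl)-4-(3,4-dimethoxybenzyl)dihydrofuran-2(3H)-one (3'-O-demethylarctigenin), via cis lactone 9 (not isolated)
Conditions: H2 (3 atm), Pd/C (10 wt %), THF, rt; filter under Ar; DBU (3 equiv), degassed THF, 60 °C; then 1 M HCl
Reagents that add atoms: none
Why: Catalytic hydrogenolysis breaks the weakest cyclopropane bond, C1–C6 (benzylic to the dimethoxyaryl donor and α to the lactone carbonyl), so C6 becomes the β-benzyl CH2 while C5 (C4 of the target, R) is untouched, the two benzyl ethers fall in the same pot, and retentive hydrogen delivery at C1 gives the trans lactone directly, with base epimerisation under thermodynamic control converting any C3 epimer 9 into 10.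

## Compound list

1 | (E)-3-(3,4-dimethoxyphenyl)prop-2-en-1-ol | COc1ccc(/C=C/CO)cc1OC | starting material
2 | 2,2,6-trimethyl-4H-1,3-dioxin-4-one | CC1=CC(=O)OC(C)(C)O1 | starting material
3 | acetylketene (but-1-ene-1,3-dione) | CC(=O)C=C=O | intermediate
4 | (E)-3-(3,4-dimethoxyphenyl)allyl 3-oxobutanoate | COc1ccc(/C=C/COC(=O)CC(C)=O)cc1OC | intermediate
5 | 1,2-bis(benzyloxy)-4-(chloromethyl)benzene | ClCc1ccc(OCc2ccccc2)c(OCc2ccccc2)c1 | starting material
6 | (E)-3-(3,4-dimethoxyphenyl)allyl 2-[3,4-bis(benzyloxy)benzyl]-3-oxobutanoate (racemic) | COc1ccc(/C=C/COC(=O)C(Cc2ccc(OCc3ccccc3)c(OCc3ccccc3)c2)C(C)=O)cc1OC | intermediate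
7 | (E)-3-(3,4-dimethoxyphenyl)allyl 3-[3,4-bis(benzyloxy)phenyl]-2-diazopropanoate | COc1ccc(/C=C/COC(=O)C(=[N+]=[N-])Cc2ccc(OCc3ccccc3)c(OCc3ccccc3)c2)cc1OC | intermediate
8 | (1S,5R,6S)-1-[3,4-bis(benzyloxy)benzyl]-6-(3,4-dimethoxyphenyl)-3-oxabicyclo[3.1.0]hexan-2-one | O=C1OC[C@@H]2[C@@H](c3ccc(OC)c(OC)c3)[C@]12Cc1ccc(OCc2ccccc2)c(OCc2ccccc2)c1 | intermediate
9 | (3S,4R)-3-(3,4-dihydroxybenzyl)-4-(3,4-dimethoxybenzyl)dihydrofuran-2(3H)-one (cis epimer) | COc1ccc(C[C@H]2COC(=O)[C@H]2Cc2ccc(O)c(O)c2)cc1OC | intermediate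
10 | (3R,4R)-3-(3,4-dihydroxybenzyl)-4-(3,4-dimethoxybenzyl)dihydrofuran-2(3H)-one (3'-O-demethylarctigenin) | COc1ccc(C[C@H]2COC(=O)[C@@H]2Cc2ccc(O)c(O)c2)cc1OC | target

## Count and risks

Total steps: 4. Longest linear sequence: 4 steps (1 → 4 → 7 → 8 → 10).

**Step 3 is the most likely to fail** (1,2-hydride shift to the cinnamate, or low ee). The fallback builds the same pair of rings from the chiral pool; it sets out from 5 and comes back at 10.
- Dibenzyl malonate and (R)-epichlorohydrin with NaOBn in THF–benzyl alcohol at 60 °C give benzyl (1R,5R)-2-oxo-3-oxabicyclo[3.1.0]hexane-1-carboxylate F1 in one operation (epoxide opening, re-closure, 3-exo cyclopropane formation with inversion at the epoxide CH, lactonisation). The spatial arrangement is that of the (1S,5R) ethyl ester; only the C1 descriptor changes with the ester.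
- (3,4-Dimethoxyphenyl)magnesium bromide with CuI (cat.) in THF at −30 °C opens the cyclopropane at its CH2. The magnesium enolate is benzylated in the same flask with 5 (NaI, DMPU, 40 °C), trans to the new 3,4-dimethoxybenzyl group, to give benzyl (3S,4R)-3-[3,4-bis(benzyloxy)benzyl]-4-(3,4-dimethoxybenzyl)-2-oxotetrahydrofuran-3-carboxylate F2.
- H2 and Pd/C in THF remove all three benzyl groups to give (3R,4R)-3-(3,4-dihydroxybenzyl)-4-(3,4-dimethoxybenzyl)-2-oxotetrahydrofuran-3-carboxylic acid F3 (not isolated), which loses CO2 at 80 °C. The DBU equilibration of step 4 then converts any 9 into 10.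

**Step 4 is second** (wrong cyclopropane bond cut, sluggish C–C hydrogenolysis at the quaternary carbon, or losses on treating the free catechol with base). The fallback separates ring opening from deprotection and uses electron transfer instead of a metal surface; it sets out from 8 and comes back at 10.
- SmI2 (2.5 equiv) with HMPA and t-BuOH in THF at −78 °C reduces the lactone carbonyl to its radical anion, which opens only the C1–C6 bond (cyclopropylcarbinyl opening to the benzylic radical). There is no cationic intermediate and the benzyl ethers survive.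
- Protonation gives the ring-opened lactone as a C3-epimer mixture: (3S,4R)-3-[3,4-bis(benzyloxy)benzyl]-4-(3,4-dimethoxybenzyl)dihydrofuran-2(3H)-one F4 and (3R,4R)-3-[3,4-bis(benzyloxy)benzyl]-4-(3,4-dimethoxybenzyl)dihydrofuran-2(3H)-one F5.
- DBU in toluene at 80 °C converts F4 into F5 with no free catechol present. H2 and Pd/C in THF then remove the two benzyl groups and give 10.

**Step 2 is third** (double alkylation, or an impure diazo ester from the one-flask sequence). The fallback makes the C–C bond by reductive condensation instead of SN2 alkylation; it sets out from 4 and comes back at 6.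
- 4 and 3,4-bis(benzyloxy)benzaldehyde with L-proline (cat.) and Hantzsch ester in EtOH at rt give the Knoevenagel adduct (E)-3-(3,4-dimethoxyphenyl)allyl 2-[3,4-bis(benzyloxy)benzylidene]-3-oxobutanoate F6 (E/Z mixture at the new double bond, not isolated).
- Hydride transfer from the Hantzsch ester reduces F6 in the same flask to 6, which cannot be alkylated a second time.
- 6 is isolated and taken to 7 with p-ABSA and DBU in MeCN in a separate flask.

## Further compounds

F1 | step 3 | benzyl (1R,5R)-2-oxo-3-oxabicyclo[3.1.0]hexane-1-carboxylate | O=C1OC[C@@H]2C[C@]12C(=O)OCc1ccccc1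
F2 | step 3 | benzyl (3S,4R)-3-[3,4-bis(benzyloxy)benzyl]-4-(3,4-dimethoxybenzyl)-2-oxotetrahydrofuran-3-carboxylate | COc1ccc(C[C@H]2COC(=O)[C@@]2(Cc2ccc(OCc3ccccc3)c(OCc3ccccc3)c2)C(=O)OCc2ccccc2)cc1OC
F3 | step 3 | (3R,4R)-3-(3,4-dihydroxybenzyl)-4-(3,4-dimethoxybenzyl)-2-oxotetrahydrofuran-3-carboxylic acid | COc1ccc(C[C@H]2COC(=O)[C@@]2(Cc2ccc(O)c(O)c2)C(O)=O)cc1OC
F4 | step 4 | (3S,4R)-3-[3,4-bis(benzyloxy)benzyl]-4-(3,4-dimethoxybenzyl)dihydrofuran-2(3H)-one | COc1ccc(C[C@H]2COC(=O)[C@H]2Cc2ccc(OCc3ccccc3)c(OCc3ccccc3)c2)cc1OC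
F5 | step 4 | (3R,4R)-3-[3,4-bis(benzyloxy)benzyl]-4-(3,4-dimethoxybenzyl)dihydrofuran-2(3H)-one | COc1ccc(C[C@H]2COC(=O)[C@@H]2Cc2ccc(OCc3ccccc3)c(OCc3ccccc3)c2)cc1OC
F6 | step 2 | (E)-3-(3,4-dimethoxyphenyl)allyl 2-[3,4-bis(benzyloxy)benzylidene]-3-oxobutanoate (E/Z mixture at the benzylidene bond) | COc1ccc(/C=C/COC(=O)C(=Cc2ccc(OCc3ccccc3)c(OCc3ccccc3)c2)C(C)=O)cc1OC
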